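Compound numbers are those of the list after the steps. The target has no stereocentre, so no step has to set or protect configuration.

## Analysis of the target

Target 22 is a 2,2-dimethylindane, a benzene ring fused to a cyclopentane, whose aromatic carbons C4, C5 and C6 carry an acetoxymethyl, a 2-chloroethyl and a butanoyloxymethyl group, while C7 is the only aromatic C–H. C2 is quaternary but bears two identical methyl groups, so the molecule has no stereocentre. The sensitive groups are two different esters of two benzylic primary alcohols, which must never be free at the same time, and a primary alkyl chloride that can eliminate to a styrene under strong base. The main difficulty is positional: three contiguous carbon arms must be placed on a pentasubstituted benzene ring. In addition, the central two-carbon arm on C5 can close a six-membered lactone or cyclic ether onto either neighbour whenever a nucleophilic oxygen faces an activated carbon. The strategy rests on the pair C5/C6: a two-carbon arm next to a one-carbon arm is, at the carboxyl oxidation level, a homophthalate (aryl–CH2CO2R beside aryl–CO2R). Without its arms the indane core has a mirror plane through C2 and the midpoint of the C5–C6 bond, so a 5,6-aryne is symmetrical and can accept the two arms in only one way.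

## Retrosynthetic reasoning

**C4 arm (22 ⇒ 21 ⇒ 19 + 20).** The acetate C–O bond is cut first, then the C4–CH2 bond, giving aryl bromide 19 and hydroxymethyl donor 20. C4 is the one ring position meta to the C6 carboxyl and activated by three alkyl groups, so a halogen can be placed there by electrophilic substitution and later exchanged for carbon. Making this arm last means its hydroxyl is the only free one when it is acetylated, so the two esters are told apart by timing. The forward coupling must work at a doubly flanked bromide under neutral conditions that spare the butanoate and the chloride.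

**C6 arm (19 ⇒ 18 ⇒ 17).** The butanoate is cut at the acyl–oxygen bond and the benzylic alcohol of 18 is traced back to the methyl benzoate of 17. The benzoate is kept as long as possible because it carries no nucleophilic oxygen that could attack the C5 chain. The forward reduction must leave the aryl bromide and the alkyl chloride alone, and acylation must follow before the new hydroxyl can displace chloride.

**C5 arm (17 ⇒ 16 ⇒ 15 ⇒ 14).** The C–Cl bond of 17 comes from the C–O bond of 16, the alcohol from acid 15, and the acid from the aliphatic ester of 14. The cut is made here because the two esters of 14 differ in kind: one is unconjugated and remote from the ring, the other conjugated and ortho-substituted. Hydroxide can therefore tell them apart, and an acid-selective hydride reagent then reduces only the arm that was freed.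

**C4 bromine (14 ⇒ 13).** The C4–Br bond is cut at the diester stage, where the C6 ester deactivates C7 most strongly and leaves C4 as the favoured site.

**Key disconnection (13 ⇒ 10 + 11 through 12).** The C5–CH2 bond and the C6–carboxyl bond are cut together, which returns both arms to one molecule of 11 and leaves the two ring carbons as the triple bond of aryne 12. This is the only place in the target where neighbouring ring carbons bear carbon arms that differ by one carbon. Both arms arrive in one step, already differentiated, and the symmetry of 12 removes any regiochemical question. The forward reaction must favour insertion over simple arylation of 11.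

**Aryne precursor (10 ⇒ 6 through 7, 8 and 9).** The C–Si and O–S bonds of 10 are cut. Silicon is first placed on the phenol oxygen (7) and moves to carbon after bromine–lithium exchange (8 to 9); the phenoxide 9 is trapped as the triflate.

**Indane core (6 ⇒ 5 ⇒ 4 ⇒ 3 ⇒ 1 + 2).** Bromine goes ortho to the hydroxyl of 5 at the less hindered C6. Phenol 5 comes from methyl ether 4, the C1 methylene of 4 from ketone 3, and the two methyl groups of 3 from 2 by double enolate alkylation of 1. Compound 1 is commercial, has its oxygen on a future aryne carbon, and its ketone activates C2 before being removed.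

## Alternatives that were turned down

Alternative 1: vinylketene benzannulation.
- Disconnection: the benzene ring is cut at C4–C5, C6–C7 and C3a–C4. Four ring carbons come from 2-diazo-1-(4,4-dimethylcyclopent-1-en-1-yl)ethan-1-one A2 and two from the siloxyalkyne {[4-(benzyloxy)but-1-yn-1-yl]oxy}triisopropylsilane A3.
- Forward key step: irradiation of A2 causes a photo-Wolff rearrangement to a vinylketene. This adds to A3 by [2+2] cycloaddition, four-electron ring opening and six-electron ring closure, and should give 5-[2-(benzyloxy)ethyl]-2,2-dimethyl-6-(triisopropylsilyloxy)indan-4-ol A1.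
- For: in A1 every ring substituent is fixed by connectivity, the C5 arm is already at the right oxidation level, and the oxygens on C4 and C6 differ (free phenol and silyl ether). On positional control this is stronger than the chosen route, which relies on an electronic bias for the C4 bromination.
- Against: in A1 the positions C4 and C6 arrive as C–O bonds, so two separate triflation and carbon-coupling cycles are needed at hindered positions, followed by the same reductions and acylations. The benzyl ether must be removed while other benzylic C–O bonds are present. A2 and A3 each need several steps, and the photochemical step limits scale.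
- Comparison: the chosen route delivers both arms as carbon at the carboxyl level from a simple diester and needs only one aryl–halogen to aryl–carbon exchange, whereas A1 needs two.

Alternative 2: enyne–ynal dehydro-Diels–Alder.
- Disconnection: C4–C5 and C3a–C7a are cut, opening both rings to the acyclic (2Z)-2-(3-chloropropylidene)-6,6-dimethyl-10-oxodeca-3,8-diyn-1-yl butanoate A5.
- Forward key step: on heating, the enyne C5=C6–C7≡C7a of A5 adds across the tethered ynal triple bond C3a≡C4. The strained cyclic allene aromatises by hydrogen shift from C5 to C7 and should give [5-(2-chloroethyl)-4-formyl-2,2-dimethylindan-6-yl]methyl butanoate A4.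
- For: in A4 all three arms are in place and only aldehyde reduction and acetylation remain. After the key step this is clearly shorter than the chosen route, and it needs no site selectivity on an arene.
- Against: A5 combines a trisubstituted enyne, a heat- and base-sensitive ynal, an ester and an alkyl chloride, and must be assembled linearly by several couplings. Unactivated enynes need high temperature, where the allene intermediate on the way to A4 can follow radical or intermolecular paths.
- Comparison: risk sits both in the precursor A5 and in a harsh key step. The chosen route has a longer endgame but a mild, precedented key step and ordinary steps around it.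

Alternative 3: acetonedicarboxylate benzannulation.
- Disconnection: C6–C7 and C3a–C4 are cut. C4, C5 and C6 come from dimethyl 3-oxopentanedioate A8 and C3a, C7a and C7 from 2-(hydroxymethylene)-4,4-dimethylcyclopentan-1-one A7.
- Forward key step: base-mediated double condensation of A8 with A7, followed by aromatisation, should give dimethyl 5-hydroxy-2,2-dimethylindane-4,6-dicarboxylate A6.
- For: A7 and A8 are simple, and the arene is reached in very few metal-free steps, with both one-carbon arms present as esters and a phenol at C5 as a coupling handle. In steps to the arene this is shorter than the chosen route.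
- Against: the two esters of A6 are near twins, both ortho to the C5 oxygen and differing only in a ring CH2 versus H neighbour, yet they must end as different esters. The C5 triflate derived from A6 is flanked by two esters, and the two-carbon arm would then sit between two carbonyls and could lactonise in either direction.
- Comparison: in the chosen route the two arms are made different from the start (benzoate and alkanoate) and the third enters at a separate time, which A6 cannot offer.

Key step: step 6

Remark on numbering: the indane core is symmetric until C4 is substituted, so the locants 5 and 6 of compound 13 are interchangeable. From compound 14 on, target numbering is used (C4 future acetoxymethyl carbon, C5 two-carbon arm, C6 one-carbon arm). Compound 20 is assumed to be purchased.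

## Route

Step 1
Reactants: 1 5-methoxy-1-indanone; 2 iodomethane
Product: 3 5-methoxy-2,2-dimethyl-1-indanone
Conditions: NaH (2.5 equiv), MeI (3 equiv), THF, 0 °C → rt
Reagents that add atoms: iodomethane (second equivalent), CI
Why: Double enolate alkylation that consumes two equivalents of 2, one for each methyl group on C2. C2 is the only enolisable position, so exhaustive methylation should stop cleanly at the gem-dimethyl ketone.

Step 2
Reactants: 3 5-methoxy-2,2-dimethyl-1-indanone
Product: 4 5-methoxy-2,2-dimethylindane
Conditions: Et3SiH (3 equiv), CF3CO2H, rt → 50 °C
Reagents that add atoms: none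
Why: Ionic hydrogenation of an aryl ketone; the benzylic cation is stabilised by the para methoxy group and is more stable than the tertiary cation a methyl shift from C2 would give, so the skeleton should not rearrange.

Step 3
Reactants: 4 5-methoxy-2,2-dimethylindane
Product: 5 2,2-dimethylindan-5-ol
Conditions: BBr3, CH2Cl2, −78 °C → rt; H2O
Reagents that add atoms: none
Why: Lewis-acid cleavage of an aryl methyl ether; nothing else in the molecule reacts with BBr3.

Step 4
Reactants: 5 2,2-dimethylindan-5-ol
Product: 6 6-bromo-2,2-dimethylindan-5-ol
Conditions: NBS (1.0 equiv), i-Pr2NH (cat.), CH2Cl2, 0 °C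
Reagents that add atoms: N-bromosuccinimide, O=C1CCC(=O)N1Br
Why: Amine-mediated ortho-bromination of a phenol; the para position is the ring-fusion carbon, and of the two ortho positions C6 is less hindered than C4, which lies next to the ring CH2.

Step 5
Reactants: 6 6-bromo-2,2-dimethylindan-5-ol
Product: 10 2,2-dimethyl-6-(trimethylsilyl)indan-5-yl trifluoromethanesulfonate, via [(6-bromo-2,2-dimethylindan-5-yl)oxy]trimethylsilane 7 (not isolated), via [(6-lithio-2,2-dimethylindan-5-yl)oxy]trimethylsilane 8 (not isolated), via lithium 2,2-dimethyl-6-(trimethylsilyl)indan-5-olate 9 (not isolated)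
Conditions: (Me3Si)2NH, THF, reflux, then evaporate; n-BuLi, THF, −78 °C → rt; Tf2O, −78 °C → rt
Reagents that add atoms: hexamethyldisilazane, C[Si](C)(C)N[Si](C)(C)C; trifluoromethanesulfonic anhydride, O=S(=O)(OS(=O)(=O)C(F)(F)F)C(F)(F)F
Why: O-silylation, bromine–lithium exchange and retro-Brook 1,3-shift of silicon from oxygen to the lithiated carbon, then O-triflation of the phenoxide; this is the standard sequence from 2-bromophenols to 2-silylaryl triflates.

Step 6
Reactants: 10 2,2-dimethyl-6-(trimethylsilyl)indan-5-yl trifluoromethanesulfonate; 11 dimethyl malonate
Product: 13 methyl 6-(2-methoxy-2-oxoethyl)-2,2-dimethylindane-5-carboxylate, via 2,2-dimethyl-5,6-didehydroindane 12 (not isolated)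
Conditions: CsF (3 equiv), 11 (3 equiv), MeCN, 80 °C
Reagents that add atoms: none
Why: Fluoride attacks silicon in 10 and triflate leaves in a 1,2-elimination, giving aryne 12, to which the anion of 11 adds at one aryne carbon. The aryl anion so formed attacks an ester carbonyl of the malonate unit it now carries (4-exo-trig), and the strained four-membered alkoxide reopens by cleaving the former malonate C–C bond, leaving a benzoate on one carbon and an ester-stabilised benzylic anion on the other; protonation by more 11 gives 13 and carries the chain. The closest known reaction type is the insertion of arynes from 2-silylaryl triflates into the C–C bond of malonates and β-keto esters (acyl-alkylation). No ring remains after the step, since the four-membered ring is only a transient, and no stereocentre is formed. Regioselectivity is not in question because the two carbons of 12 are related by the mirror plane through C2. The step needs chemoselectivity for insertion over plain α-arylation: with anhydrous CsF in MeCN the only proton source is 11 itself, which the intramolecular carbonyl attack should outpace, and the excess of 11 keeps the less acidic CH2 of 13 from being arylated a second time.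

Step 7
Reactants: 13 methyl 6-(2-methoxy-2-oxoethyl)-2,2-dimethylindane-5-carboxylate
Product: 14 methyl 4-bromo-5-(2-methoxy-2-oxoethyl)-2,2-dimethylindane-6-carboxylate
Conditions: NBS (1.05 equiv), CF3CO2H, H2SO4 (cat.), rt, dark
Reagents that add atoms: N-bromosuccinimide, O=C1CCC(=O)N1Br
Why: Electrophilic aromatic bromination in acid; C4 is ortho to two alkyl groups, para to a third and meta to the ester, whereas C7 is ortho to the ester, so C4 should be strongly preferred, and ionic conditions in the dark avoid benzylic radical bromination.

Step 8
Reactants: 14 methyl 4-bromo-5-(2-methoxy-2-oxoethyl)-2,2-dimethylindane-6-carboxylate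
Product: 15 2-[4-bromo-6-(methoxycarbonyl)-2,2-dimethylindan-5-yl]acetic acid
Conditions: LiOH·H2O (1.05 equiv), THF/H2O, 0 °C; then aq. HCl
Reagents that add atoms: lithium hydroxide, [Li+].[OH-]
Why: Selective saponification; the unconjugated arylacetic ester is attacked by hydroxide faster than the conjugated, ortho-substituted benzoate, and the carboxylate formed discourages a second attack.

Step 9
Reactants: 15 2-[4-bromo-6-(methoxycarbonyl)-2,2-dimethylindan-5-yl]acetic acid
Product: 16 methyl 4-bromo-5-(2-hydroxyethyl)-2,2-dimethylindane-6-carboxylate
Conditions: BH3·THF, THF, 0 °C → rt; MeOH quench, neutral work-up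
Reagents that add atoms: none
Why: Borane reduces a carboxylic acid through its acyloxyborane much faster than a methyl benzoate and does not touch an aryl bromide; 16 is kept neutral and cold and used at once so that it does not lactonise onto the C6 ester.

Step 10
Reactants: 16 methyl 4-bromo-5-(2-hydroxyethyl)-2,2-dimethylindane-6-carboxylate
Product: 17 methyl 4-bromo-5-(2-chloroethyl)-2,2-dimethylindane-6-carboxylate
Conditions: PPh3, NCS, CH2Cl2, 0 °C → rt
Reagents that add atoms: N-chlorosuccinimide, O=C1CCC(=O)N1Cl
Why: Appel-type chlorination; chloride displaces the alkoxyphosphonium group at an unhindered primary carbon under neutral conditions.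

Step 11
Reactants: 17 methyl 4-bromo-5-(2-chloroethyl)-2,2-dimethylindane-6-carboxylate
Product: 18 [4-bromo-5-(2-chloroethyl)-2,2-dimethylindan-6-yl]methanol
Conditions: i-Bu2AlH (2.5 equiv), CH2Cl2, −78 → 0 °C; aq. potassium sodium tartrate
Reagents that add atoms: none
Why: Hydride reduction of an ester to the primary alcohol; i-Bu2AlH at low temperature leaves aryl bromides and primary alkyl chlorides intact, and the aluminium alkoxide is too weak a nucleophile to displace the chloride.

Step 12
Reactants: 18 [4-bromo-5-(2-chloroethyl)-2,2-dimethylindan-6-yl]methanol
Product: 19 [4-bromo-5-(2-chloroethyl)-2,2-dimethylindan-6-yl]methyl butanoate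
Conditions: (n-PrCO)2O, Et3N, DMAP (cat.), CH2Cl2, 0 °C → rt
Reagents that add atoms: butanoic anhydride, CCCC(=O)OC(=O)CCC
Why: DMAP-catalysed acylation of a primary benzylic alcohol; it is fast at 0 °C, so the hydroxyl is capped before it can cyclise onto the chloroethyl arm.

Step 13
Reactants: 19 [4-bromo-5-(2-chloroethyl)-2,2-dimethylindan-6-yl]methyl butanoate; 20 (tributylstannyl)methanol
Product: 21 [5-(2-chloroethyl)-4-(hydroxymethyl)-2,2-dimethylindan-6-yl]methyl butanoate
Conditions: Pd(PPh3)4 (10 mol %), 1,4-dioxane, 100 °C
Reagents that add atoms: none
Why: Stille (Kosugi–Migita–Stille) coupling in which the oxygen-bearing methyl group transfers from tin in preference to butyl; the neutral conditions spare the butanoate, and zerovalent palladium with PPh3 does not insert into an unactivated primary alkyl chloride.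

Step 14
Reactants: 21 [5-(2-chloroethyl)-4-(hydroxymethyl)-2,2-dimethylindan-6-yl]methyl butanoate
Product: 22 [4-(acetoxymethyl)-5-(2-chloroethyl)-2,2-dimethylindan-6-yl]methyl butanoate
Conditions: Ac2O, pyridine, DMAP (cat.), CH2Cl2, 0 °C
Reagents that add atoms: acetic anhydride, CC(=O)OC(C)=O
Why: DMAP-catalysed acetylation of the only free hydroxyl; the mild base and low temperature leave the butanoate and the chloride untouched.

## Compound list

1 | 5-methoxy-1-indanone | COc1ccc2c(c1)CCC2=O | starting material
2 | iodomethane | CI | starting material
3 | 5-methoxy-2,2-dimethyl-1-indanone | COc1ccc2c(c1)CC(C)(C)C2=O | intermediate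
4 | 5-methoxy-2,2-dimethylindane | COc1ccc2c(c1)CC(C)(C)C2 | intermediate
5 | 2,2-dimethylindan-5-ol | Oc1ccc2c(c1)CC(C)(C)C2 | intermediate
6 | 6-bromo-2,2-dimethylindan-5-ol | Oc1cc2c(cc1Br)CC(C)(C)C2 | intermediate
7 | [(6-bromo-2,2-dimethylindan-5-yl)oxy]trimethylsilane | C[Si](C)(C)Oc1cc2c(cc1Br)CC(C)(C)C2 | intermediate (not isolated)
8 | [(6-lithio-2,2-dimethylindan-5-yl)oxy]trimethylsilane | C[Si](C)(C)Oc1cc2c(cc1[Li])CC(C)(C)C2 | intermediate (not isolated)
9 | lithium 2,2-dimethyl-6-(trimethylsilyl)indan-5-olate | [Li+].[O-]c1cc2c(cc1[Si](C)(C)C)CC(C)(C)C2 | intermediate (not isolated)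
10 | 2,2-dimethyl-6-(trimethylsilyl)indan-5-yl trifluoromethanesulfonate | CC1(C)Cc2cc(OS(=O)(=O)C(F)(F)F)c([Si](C)(C)C)cc2C1 | intermediate
11 | dimethyl malonate | COC(=O)CC(=O)OC | starting material
12 | 2,2-dimethyl-5,6-didehydroindane (aryne) | CC1(C)CC2=CC#CC=C2C1 | intermediate (not isolated)
13 | methyl 6-(2-methoxy-2-oxoethyl)-2,2-dimethylindane-5-carboxylate (target numbering: ester on C6, acetic arm on C5) | COC(=O)Cc1cc2c(cc1C(=O)OC)CC(C)(C)C2 | intermediate
14 | methyl 4-bromo-5-(2-methoxy-2-oxoethyl)-2,2-dimethylindane-6-carboxylate | COC(=O)Cc1c(Br)c2c(cc1C(=O)OC)CC(C)(C)C2 | intermediate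
15 | 2-[4-bromo-6-(methoxycarbonyl)-2,2-dimethylindan-5-yl]acetic acid | OC(=O)Cc1c(Br)c2c(cc1C(=O)OC)CC(C)(C)C2 | intermediate
16 | methyl 4-bromo-5-(2-hydroxyethyl)-2,2-dimethylindane-6-carboxylate | OCCc1c(Br)c2c(cc1C(=O)OC)CC(C)(C)C2 | intermediate
17 | methyl 4-bromo-5-(2-chloroethyl)-2,2-dimethylindane-6-carboxylate | COC(=O)c1cc2c(c(Br)c1CCCl)CC(C)(C)C2 | intermediate
18 | [4-bromo-5-(2-chloroethyl)-2,2-dimethylindan-6-yl]methanol | OCc1cc2c(c(Br)c1CCCl)CC(C)(C)C2 | intermediate
19 | [4-bromo-5-(2-chloroethyl)-2,2-dimethylindan-6-yl]methyl butanoate | CCCC(=O)OCc1cc2c(c(Br)c1CCCl)CC(C)(C)C2 | intermediate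
20 | (tributylstannyl)methanol | CCCC[Sn](CCCC)(CCCC)CO | starting material
21 | [5-(2-chloroethyl)-4-(hydroxymethyl)-2,2-dimethylindan-6-yl]methyl butanoate | CCCC(=O)OCc1cc2c(c(CO)c1CCCl)CC(C)(C)C2 | intermediate
22 | [4-(acetoxymethyl)-5-(2-chloroethyl)-2,2-dimethylindan-6-yl]methyl butanoate | CCCC(=O)OCc1cc2c(c(COC(C)=O)c1CCCl)CC(C)(C)C2 | target

## Step count and least certain steps

Total: 14 steps. Longest linear sequence: 14 steps (1 → 22); 2, 11 and 20 enter as purchased partners.

**Step 6 (key step).** The aryl anion may be protonated before it closes onto the ester, giving simple α-arylation of 11, or the product may be arylated a second time at its benzylic CH2. Both would erode the insertion. Fallback: set out from 6. Carbonylation of the aryl bromide (Pd(OAc)2, 1,3-bis(diphenylphosphino)propane, CO, Et3N, MeOH/DMSO, 80 °C) should give methyl 6-hydroxy-2,2-dimethylindane-5-carboxylate F1. Triflation (Tf2O, pyridine) gives methyl 2,2-dimethyl-6-(trifluoromethylsulfonyloxy)indane-5-carboxylate F2. Negishi coupling with BrZnCH2CO2Me under Pd(PPh3)4 in THF then comes back to the route at 13. The symmetry of the core makes it irrelevant which position receives which arm.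

**Step 13.** Oxidative addition and transmetalation at a bromide flanked on both sides may be slow, so protodestannylation of 20 could outrun coupling. At 100 °C the new benzylic hydroxyl may also close onto the chloroethyl arm to a cyclic ether. Fallback: set out from 19. Stille coupling with tributyl(vinyl)stannane, whose vinyl group transfers far faster, should give [5-(2-chloroethyl)-4-ethenyl-2,2-dimethylindan-6-yl]methyl butanoate F3. Ozonolysis (O3, CH2Cl2, −78 °C; Me2S) gives [5-(2-chloroethyl)-4-formyl-2,2-dimethylindan-6-yl]methyl butanoate F4. NaBH4 in MeOH at 0 °C then comes back at 21, so the hydroxyl appears only at low temperature.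

**Step 8 (with the handling of 16 in step 9).** Discrimination between the two esters may be incomplete, leading to over-hydrolysis, and hydroxy ester 16 may lactonise before it is chlorinated. Fallback: set out from 14 and use the lactone deliberately. LiAlH4 in THF at 0 °C reduces both esters to [4-bromo-5-(2-hydroxyethyl)-2,2-dimethylindan-6-yl]methanol F5. MnO2 oxidises only the benzylic alcohol, and the lactol that forms is oxidised on to the six-membered lactone of 4-bromo-5-(2-hydroxyethyl)-2,2-dimethylindane-6-carboxylic acid F6, in which the C6 carbonyl is joined through O–CH2–CH2 to C5. SOCl2 with catalytic ZnCl2 opens the lactone to 4-bromo-5-(2-chloroethyl)-2,2-dimethylindane-6-carbonyl chloride F7, and MeOH comes back at 17.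

**Step 7.** Bromination may also occur at C7 or at the enolisable benzylic CH2 of the acetic arm, which is only a weak ortho director. Fallback: set out from 13 and move the bromination later. Selective saponification as in step 8 gives 2-[6-(methoxycarbonyl)-2,2-dimethylindan-5-yl]acetic acid F8. BH3·THF gives methyl 6-(2-hydroxyethyl)-2,2-dimethylindane-5-carboxylate F9, and PPh3/NCS gives methyl 6-(2-chloroethyl)-2,2-dimethylindane-5-carboxylate F10. In F10 the arm is a plain alkyl group with no enolisable position; bromination under the conditions of step 7 then comes back at 17.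

## Further compounds

F1 | step 6 | methyl 6-hydroxy-2,2-dimethylindane-5-carboxylate | COC(=O)c1cc2c(cc1O)CC(C)(C)C2
F2 | step 6 | methyl 2,2-dimethyl-6-(trifluoromethylsulfonyloxy)indane-5-carboxylate | COC(=O)c1cc2c(cc1OS(=O)(=O)C(F)(F)F)CC(C)(C)C2
F3 | step 13 | [5-(2-chloroethyl)-4-ethenyl-2,2-dimethylindan-6-yl]methyl butanoate | CCCC(=O)OCc1cc2c(c(C=C)c1CCCl)CC(C)(C)C2
F4 | step 13 | [5-(2-chloroethyl)-4-formyl-2,2-dimethylindan-6-yl]methyl butanoate | CCCC(=O)OCc1cc2c(c(C=O)c1CCCl)CC(C)(C)C2
F5 | step 8 | [4-bromo-5-(2-hydroxyethyl)-2,2-dimethylindan-6-yl]methanol | OCCc1c(Br)c2c(cc1CO)CC(C)(C)C2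
F6 | step 8 | six-membered lactone of 4-bromo-5-(2-hydroxyethyl)-2,2-dimethylindane-6-carboxylic acid | O=C1OCCc2c(Br)c3c(cc21)CC(C)(C)C3
F7 | step 8 | 4-bromo-5-(2-chloroethyl)-2,2-dimethylindane-6-carbonyl chloride | O=C(Cl)c1cc2c(c(Br)c1CCCl)CC(C)(C)C2
F8 | step 7 | 2-[6-(methoxycarbonyl)-2,2-dimethylindan-5-yl]acetic acid | OC(=O)Cc1cc2c(cc1C(=O)OC)CC(C)(C)C2
F9 | step 7 | methyl 6-(2-hydroxyethyl)-2,2-dimethylindane-5-carboxylate | OCCc1cc2c(cc1C(=O)OC)CC(C)(C)C2
F10 | step 7 | methyl 6-(2-chloroethyl)-2,2-dimethylindane-5-carboxylate | COC(=O)c1cc2c(cc1CCCl)CC(C)(C)C2
A1 | alternative 1 | 5-[2-(benzyloxy)ethyl]-2,2-dimethyl-6-(triisopropylsilyloxy)indan-4-ol | Oc1c(CCOCc2ccccc2)c(O[Si](C(C)C)(C(C)C)C(C)C)cc2c1CC(C)(C)C2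
A2 | alternative 1 | 2-diazo-1-(4,4-dimethylcyclopent-1-en-1-yl)ethan-1-one | [N-]=[N+]=CC(=O)C1=CCC(C)(C)C1
A3 | alternative 1 | {[4-(benzyloxy)but-1-yn-1-yl]oxy}triisopropylsilane | CC(C)[Si](C(C)C)(C(C)C)OC#CCCOCc1ccccc1
A4 | alternative 2 | [5-(2-chloroethyl)-4-formyl-2,2-dimethylindan-6-yl]methyl butanoate | CCCC(=O)OCc1cc2c(c(C=O)c1CCCl)CC(C)(C)C2
A5 | alternative 2 | (2Z)-2-(3-chloropropylidene)-6,6-dimethyl-10-oxodeca-3,8-diyn-1-yl butanoate | CCCC(=O)OC/C(=C\CCCl)C#CCC(C)(C)CC#CC=O
A6 | alternative 3 | dimethyl 5-hydroxy-2,2-dimethylindane-4,6-dicarboxylate | COC(=O)c1cc2c(c(C(=O)OC)c1O)CC(C)(C)C2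
A7 | alternative 3 | 2-(hydroxymethylene)-4,4-dimethylcyclopentan-1-one | O=C1CC(C)(C)CC1=CO
A8 | alternative 3 | dimethyl 3-oxopentanedioate | COC(=O)CC(=O)CC(=O)OC
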